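The flavanone is disconnected at the aryl ether bond O1–C8a of ring C. Because O1 sits on the C2 stereocentre, that centre can be made beforehand as a secondary benzylic carbinol by catalyst-controlled ketone reduction and then simply arylated: an intramolecular palladium-catalysed C–O coupling between the C2 hydroxyl and the bromine-bearing C8a of ring A closes ring C in one operation without touching the C2–O bond, so the (S) configuration is carried through. The cyclisation substrate is an open-chain (1S)-1,3-diarylpropan-1-ol carrying the ortho-bromide on the future ring A, the geranyl ether on ring B, and the future C4 carbonyl masked as a silyl-protected carbinol.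

Key step: step 6

Remark on the chemistry: flavan numbering is used (O1, C2, C3, C4, C4a, C5 to C8, C8a; ring A is the benzo ring, ring B the 2-aryl group, ring C the pyran ring), and "geranyl" means (2E)-3,7-dimethylocta-2,6-dien-1-yl. The aldol-derived carbinol carbon (C3 of the open chain, C4 of the flavan) is formed racemic and carried as both epimers, so it is written without a stereodescriptor until it is oxidised in step 8.

Step 1
Reactants: 1 4-hydroxyacetophenone; 2 geranyl bromide
Product: 3 4'-(geranyloxy)acetophenone
Conditions: K2CO3, acetone, reflux
Reagents that add atoms: none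
Why: Williamson ether synthesis in which the acyl-stabilised phenoxide displaces the primary allylic bromide by SN2 at the unsubstituted terminus, so the (E)-geometry of the geranyl unit is preserved and O-alkylation is favoured in the polar aprotic medium.

Step 2
Reactants: 4 2-bromo-4-hydroxybenzaldehyde
Product: 5 2-bromo-4-(triisopropylsilyloxy)benzaldehyde
Conditions: iPr3SiCl, imidazole, DMF, 0 °C to rt
Reagents that add atoms: triisopropylsilyl chloride, CC(C)[Si](Cl)(C(C)C)C(C)C
Why: Imidazole-promoted O-silylation of a phenol, the bulky triisopropylsilyl aryl ether being chosen because it should withstand the lithium enolate, the borane reduction and the carbonate base of later steps and still fall to fluoride at the end.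

Step 3
Reactants: 3 4'-(geranyloxy)acetophenone; 5 2-bromo-4-(triisopropylsilyloxy)benzaldehyde
Product: 7 racemic 3-[2-bromo-4-(triisopropylsilyloxy)phenyl]-1-[4-(geranyloxy)phenyl]-3-hydroxypropan-1-one, via lithium enolate 6 (not isolated)
Conditions: LiN(iPr)2, THF, −78 °C; then 5, −78 °C; AcOH quench at −78 °C
Reagents that add atoms: none
Why: Directed aldol addition of a preformed kinetic lithium enolate to a non-enolisable aromatic aldehyde, quenched cold so that retro-aldol cleavage and dehydration to the chalcone are avoided; the new carbinol centre is formed racemic, which is acceptable because it later becomes the C4 carbonyl.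

Step 4
Reactants: 7 racemic 3-[2-bromo-4-(triisopropylsilyloxy)phenyl]-1-[4-(geranyloxy)phenyl]-3-hydroxypropan-1-one
Product: 8 racemic 3-[2-bromo-4-(triisopropylsilyloxy)phenyl]-1-[4-(geranyloxy)phenyl]-3-(triethylsilyloxy)propan-1-one
Conditions: Et3SiCl, imidazole, DMAP (cat.), CH2Cl2, 0 °C to rt
Reagents that add atoms: triethylsilyl chloride, CC[Si](Cl)(CC)CC
Why: Imidazole-mediated silylation of the secondary aldol hydroxyl under conditions too mild for retro-aldol or elimination, giving a triethylsilyl ether that blocks this oxygen through reduction and coupling and can later be cleaved beside the aryl triisopropylsilyl ether.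

Step 5
Reactants: 8 racemic 3-[2-bromo-4-(triisopropylsilyloxy)phenyl]-1-[4-(geranyloxy)phenyl]-3-(triethylsilyloxy)propan-1-one
Product: 9 (1S)-3-[2-bromo-4-(triisopropylsilyloxy)phenyl]-1-[4-(geranyloxy)phenyl]-3-(triethylsilyloxy)propan-1-ol (both C3 epimers)
Conditions: (R)-2-methyl-CBS-oxazaborolidine (20 mol%), catecholborane, toluene, −78 to −40 °C; then H2O
Reagents that add atoms: none
Why: Corey–Bakshi–Shibata reduction in which the (R)-oxazaborolidine binds the carbonyl oxygen anti to the larger aryl group and directs hydride to the Re face, which should give the (1S)-carbinol under catalyst control for both enantiomers of the ketone (the remote, non-chelating silyloxy centre exerts little 1,3-induction), while catecholborane at low temperature leaves the trisubstituted geranyl alkenes unhydroborated.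

Step 6
Reactants: 9 (1S)-3-[2-bromo-4-(triisopropylsilyloxy)phenyl]-1-[4-(geranyloxy)phenyl]-3-(triethylsilyloxy)propan-1-ol (both C3 epimers)
Product: 10 (2S)-4'-(geranyloxy)-4-(triethylsilyloxy)-7-(triisopropylsilyloxy)flavan (both C4 epimers)
Conditions: Pd(OAc)2 (5 mol%), rac-2-(di-tert-butylphosphino)-1,1'-binaphthyl (6 mol%), Cs2CO3, toluene, 65 °C
Reagents that add atoms: none
Why: Pd(OAc)2 is reduced in situ to a zerovalent palladium monophosphine complex that inserts into the C8a–Br bond of ring A, the tethered C2 hydroxyl then binds and is deprotonated by Cs2CO3 to give a seven-membered aryl(alkoxo)palladium chelate, and C–O reductive elimination releases the flavan and returns zerovalent palladium. The closest known reaction type is the Buchwald–Hartwig-type intramolecular etherification of secondary alcohols with ortho-bromoarenes, an established route to chromans. Ring C is closed as a six-membered ring at the O1–C8a bond by metal-mediated intramolecular displacement of bromide on the unactivated ring A, the three-carbon tether C2–C3–C4 placing the oxygen exactly where a six-membered ring forms. No stereocentre is created: the C2–O bond is never broken, so the (S) configuration from step 5 is retained by construction, and both C4 epimers should cyclise because C4 only carries a spectator silyl ether. The step needs C–O reductive elimination to outrun β-hydride elimination of the benzylic palladium alkoxide (which would give the debrominated ketone) and Ar–Br insertion to outrun ionisation of the allylic aryl ether; the bulky electron-rich di-tert-butylbiarylphosphine favours the former, while in the substrate the intramolecular six-ring geometry, the absence of any carbonyl or free phenol (C4–O and C7–O are silylated, so no retro-aldol, elimination or phenoxide interference) and the hindered trisubstituted geranyl alkene (a poor partner for π-allyl formation) secure the latter. The weak, insoluble carbonate in toluene keeps the concentration of free alkoxide low, which should suppress 1,3-migration of the triethylsilyl group and cleavage of the aryl silyl ether.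

Step 7
Reactants: 10 (2S)-4'-(geranyloxy)-4-(triethylsilyloxy)-7-(triisopropylsilyloxy)flavan (both C4 epimers)
Product: 11 (2S)-4'-(geranyloxy)-7-(triisopropylsilyloxy)flavan-4-ol (both C4 epimers)
Conditions: AcOH/THF/H2O (3:1:1), 0 °C to rt
Reagents that add atoms: none
Why: Acid-catalysed hydrolysis of the alkyl triethylsilyl ether, which is far more acid-labile than the aryl triisopropylsilyl ether; water is the only nucleophile, so any reversible ionisation at the electron-rich benzylic C4 merely returns the alcohol (whose configuration is irrelevant), and acetic acid is too weak to cleave the geranyl ether or disturb the C2–O1 bond.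

Step 8
Reactants: 11 (2S)-4'-(geranyloxy)-7-(triisopropylsilyloxy)flavan-4-ol (both C4 epimers)
Product: 12 (2S)-4'-(geranyloxy)-7-(triisopropylsilyloxy)flavanone
Conditions: Dess–Martin periodinane, pyridine, CH2Cl2, 0 °C to rt
Reagents that add atoms: none
Why: Dess–Martin oxidation of the secondary benzylic alcohol under near-neutral, non-basic conditions should converge both C4 epimers onto one flavanone without opening ring C, so C2 is untouched, and the alkenes and the aryl silyl ether are inert to the reagent.

Step 9
Reactants: 12 (2S)-4'-(geranyloxy)-7-(triisopropylsilyloxy)flavanone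
Product: 13 (2S)-4'-(geranyloxy)-7-hydroxyflavanone (CNP0302343.1)
Conditions: Bu4NF/AcOH (1:1), THF, 0 °C
Reagents that add atoms: none
Why: Fluoride-mediated cleavage of the aryl silyl ether driven by Si–F bond formation, buffered with acetic acid so that neither fluoride nor the liberated 7-phenoxide can trigger the base-induced retro-oxa-Michael opening to the 2'-hydroxychalcone that would racemise C2.

Compound list
1 | 4-hydroxyacetophenone | CC(=O)c1ccc(O)cc1 | starting material
2 | geranyl bromide, (2E)-1-bromo-3,7-dimethylocta-2,6-diene | CC(C)=CCC/C(C)=C/CBr | starting material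
3 | 4'-(geranyloxy)acetophenone | CC(C)=CCC/C(C)=C/COc1ccc(C(C)=O)cc1 | intermediate
4 | 2-bromo-4-hydroxybenzaldehyde | O=Cc1ccc(O)cc1Br | starting material
5 | 2-bromo-4-(triisopropylsilyloxy)benzaldehyde | O=Cc1ccc(O[Si](C(C)C)(C(C)C)C(C)C)cc1Br | intermediate
6 | lithium enolate of 3, lithium 1-[4-(geranyloxy)phenyl]ethen-1-olate | CC(C)=CCC/C(C)=C/COc1ccc(C(=C)O[Li])cc1 | intermediate (not isolated)
7 | racemic 3-[2-bromo-4-(triisopropylsilyloxy)phenyl]-1-[4-(geranyloxy)phenyl]-3-hydroxypropan-1-one | CC(C)=CCC/C(C)=C/COc1ccc(C(=O)CC(O)c2ccc(O[Si](C(C)C)(C(C)C)C(C)C)cc2Br)cc1 | intermediate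
8 | racemic 3-[2-bromo-4-(triisopropylsilyloxy)phenyl]-1-[4-(geranyloxy)phenyl]-3-(triethylsilyloxy)propan-1-one | CC(C)=CCC/C(C)=C/COc1ccc(C(=O)CC(O[Si](CC)(CC)CC)c2ccc(O[Si](C(C)C)(C(C)C)C(C)C)cc2Br)cc1 | intermediate
9 | (1S,3RS)-3-[2-bromo-4-(triisopropylsilyloxy)phenyl]-1-[4-(geranyloxy)phenyl]-3-(triethylsilyloxy)propan-1-ol, both C3 epimers | CC(C)=CCC/C(C)=C/COc1ccc([C@@H](O)CC(O[Si](CC)(CC)CC)c2ccc(O[Si](C(C)C)(C(C)C)C(C)C)cc2Br)cc1 | intermediate
10 | (2S,4RS)-4'-(geranyloxy)-4-(triethylsilyloxy)-7-(triisopropylsilyloxy)flavan, both C4 epimers | CC(C)=CCC/C(C)=C/COc1ccc([C@@H]2CC(O[Si](CC)(CC)CC)c3ccc(O[Si](C(C)C)(C(C)C)C(C)C)cc3O2)cc1 | intermediate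
11 | (2S,4RS)-4'-(geranyloxy)-7-(triisopropylsilyloxy)flavan-4-ol, both C4 epimers | CC(C)=CCC/C(C)=C/COc1ccc([C@@H]2CC(O)c3ccc(O[Si](C(C)C)(C(C)C)C(C)C)cc3O2)cc1 | intermediate
12 | (2S)-4'-(geranyloxy)-7-(triisopropylsilyloxy)flavanone | CC(C)=CCC/C(C)=C/COc1ccc([C@@H]2CC(=O)c3ccc(O[Si](C(C)C)(C(C)C)C(C)C)cc3O2)cc1 | intermediate
13 | (2S)-4'-(geranyloxy)-7-hydroxyflavanone, (2S)-2-{4-[(2E)-3,7-dimethylocta-2,6-dien-1-yloxy]phenyl}-7-hydroxychroman-4-one | CC(C)=CCC/C(C)=C/COc1ccc([C@@H]2CC(=O)c3ccc(O)cc3O2)cc1 | target

Total step count: 9. Longest linear sequence: 8 steps (steps 1 and 3 to 9 from compound 1, or equally steps 2 to 9 from compound 4).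

Steps most likely to fail

1. Step 6. The palladium alkoxide may undergo β-hydride elimination faster than C–O reductive elimination, which would oxidise the carbinol and remove the bromine reductively. The catalyst may also ionise the geranyl aryl ether, or the triethylsilyl group may migrate to the C1 oxygen before ring closure. The fallback closes the same ring C at the other ether bond, O1–C2, by a Mitsunobu reaction with inversion. It sets out from ketone 8. Reduction with (S)-2-methyl-CBS-oxazaborolidine and catecholborane should give the (1R)-3-[2-bromo-4-(triisopropylsilyloxy)phenyl]-1-[4-(geranyloxy)phenyl]-3-(triethylsilyloxy)propan-1-ol F1. Miyaura borylation (PdCl2(dppf), B2pin2, KOAc, dioxane, 80 °C) should convert the aryl bromide into the aryl pinacol boronate F2. Oxidation with NaBO3·4H2O in THF/H2O should then give the ortho-hydroxyaryl carbinol F3. Mitsunobu cyclisation (PPh3, diisopropyl azodicarboxylate, THF, 0 °C) lets the phenol displace the activated benzylic hydroxyl with inversion, and the fallback comes back to the route at the (2S)-flavan 10. Its weakness is partial ionisation of the electron-rich benzylic centre, which is why coupling with retention is preferred.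

2. Step 5. Catalyst control may be incomplete for the enantiomer of 8 in which the C3 centre is mismatched with the oxazaborolidine, which would erode the enantiomeric purity at C1. The borane may also add to the geranyl alkenes. The fallback replaces the oxazaborolidine–borane reduction by a different reaction type, Noyori asymmetric transfer hydrogenation with RuCl[(S,S)-TsDPEN](p-cymene) and HCO2H/Et3N kept near neutrality to spare the triethylsilyl ether. This ruthenium hydride, bifunctional mechanism involves no boron hydride and is known to give (S)-carbinols from aryl alkyl ketones. It sets out from 8 and comes back at 9 (no new compound, F0). If facial control is still uneven between the two C3 epimers of 9, they are diastereomers and can be separated so that only the purer one is advanced.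

3. Step 7. Acid may ionise the electron-rich benzylic C4 and lead to dehydration to the flav-3-ene. The triethylsilyl ether may cleave too slowly, or the aryl silyl ether may be lost prematurely. The fallback avoids selective acidolysis altogether. It sets out from 10, where treatment with excess Bu4NF in THF should remove both silyl groups while no base-sensitive carbonyl is present, giving the (2S)-4'-(geranyloxy)flavan-4,7-diol F4. Chemoselective oxidation of the para-hydroxy-activated benzylic alcohol with activated MnO2 in CH2Cl2 at rt should then give the flavanone directly. The fallback comes back to the route at the target 13 and bypasses steps 8 and 9 as well.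

Further compounds
F1 | step 6 | (1R)-3-[2-bromo-4-(triisopropylsilyloxy)phenyl]-1-[4-(geranyloxy)phenyl]-3-(triethylsilyloxy)propan-1-ol, both C3 epimers | CC(C)=CCC/C(C)=C/COc1ccc([C@H](O)CC(O[Si](CC)(CC)CC)c2ccc(O[Si](C(C)C)(C(C)C)C(C)C)cc2Br)cc1
F2 | step 6 | (1R)-1-[4-(geranyloxy)phenyl]-3-[2-(4,4,5,5-tetramethyl-1,3,2-dioxaborolan-2-yl)-4-(triisopropylsilyloxy)phenyl]-3-(triethylsilyloxy)propan-1-ol, both C3 epimers | CC(C)=CCC/C(C)=C/COc1ccc([C@H](O)CC(O[Si](CC)(CC)CC)c2ccc(O[Si](C(C)C)(C(C)C)C(C)C)cc2B3OC(C)(C)C(C)(C)O3)cc1
F3 | step 6 | (1R)-1-[4-(geranyloxy)phenyl]-3-[2-hydroxy-4-(triisopropylsilyloxy)phenyl]-3-(triethylsilyloxy)propan-1-ol, both C3 epimers | CC(C)=CCC/C(C)=C/COc1ccc([C@H](O)CC(O[Si](CC)(CC)CC)c2ccc(O[Si](C(C)C)(C(C)C)C(C)C)cc2O)cc1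
F0 | step 5 | none | none
F4 | step 7 | (2S)-4'-(geranyloxy)flavan-4,7-diol, both C4 epimers | CC(C)=CCC/C(C)=C/COc1ccc([C@@H]2CC(O)c3ccc(O)cc3O2)cc1
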